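Assumption (a remark on the chemistry): target 16 is treated as the tautomer drawn, with the quinonoid carbonyl at C6 and a free 4-hydroxyphenyl group at C3. A proton shift to the tautomer with the carbonyl on the pendant ring does not give a separate compound to be made.

## The problem

Target 16 is a benzofuran-2,6-dione in which a five-membered enol lactone (O1, C2, C3, C3a, C7a) is fused to a six-membered ring at the quinone methide oxidation level (C3=C3a, C4=C5, C7=C7a, C6=O). Every ring position is substituted (phenyl at C4 and C7, methoxy at C5, carbonyl oxygen at C6, lactone oxygen at C7a, a 4-hydroxyphenyl group at C3), so the synthesis is mainly a problem of placing six different substituents on one benzene ring, three of them oxygen atoms of which only one is methylated. The target has no stereocentre; the only one that appears on the way, C3 of dihydro compound 15, is formed racemic and erased by the last oxidation, so no stereocentre has to control another. The cross-conjugated quinone methide is an electrophile and an oxidant, the enol lactone opens with hydroxide or alkoxide, and the free phenol makes the chromophore base-sensitive, so this array should be unveiled last, under neutral conditions, with no deprotection after it. The enabling feature is that the lactone carbonyl C2 lies between the phenolic oxygen O1 and the doubly benzylic carbon C3. Cut at O1–C2 and C2–C3, this is an ortho-quinone methide (O1=C7a–C3a=C3) plus one molecule of carbon monoxide, and that quinone methide is the dehydration product of a phenol and an aromatic aldehyde joined at C3–C3a. Because C6 carries oxygen para to C3a, the aromatic 6-hydroxybenzofuranone 15 is the dihydro form of 16, so all bond construction can be done on benzenoid compounds.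

## Retrosynthesis

**16 to 15.** No skeletal bond is cut; the hydrogens at C3 and at the C6 oxygen are put back. This moves every C–C and C–O bond formation away from the electrophilic quinone methide. Building the lactone at the quinone methide level would expose the chromophore to each later reagent. Precursor 15 is an ordinary phenolic lactone. The forward step needs only a neutral two-electron oxidant that abstracts the C3 hydrogen, which is doubly benzylic, alpha to the lactone carbonyl and para-related to the C6 hydroxyl.

**15 to 10, 11 and 12.** Three bonds are cut: O1–C2, C2–C3 and C3–C3a. Cutting only two of them, C3–C3a and O1–C2, would need a partner that already contains the C2–C3 bond; that option is held in reserve as the fallback to step 7. Cutting O1–C7a instead leads to an oxidative ring closure (Alternative 2). The three-bond cut gives the simplest pieces: the commodity aldehyde 11, carbon monoxide 12 and resorcinol 10, which holds all the complexity. In the forward direction carbinol 13 and ortho-quinone methide 14 are expected in the flask. The reaction must be site-selective on 10, which has a single unsubstituted ring carbon, and palladium with carbon monoxide 12 must capture 14 faster than a second molecule of 10 does.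

**10 to 8.** The C–O bond of the hydroxyl that becomes O1 is cut back to a C–Br bond, and the other hydroxyl is masked as an acetate. The oxygen to be introduced is para to the methoxy group, a position that electrophilic bromination reaches once the phenol is an acetate. Direct oxidation of free phenol 6 would go para to its hydroxyl, the wrong carbon. In the forward step hydroxide is both the oxygen source for the palladium-catalysed coupling and the reagent that removes the acetate, through bromophenol 9.

**8 to 7 to 6.** The C–Br bond and the O-acetyl bond are removed in turn. Acetylation is needed only to hand regiocontrol from the hydroxyl to the methoxy group. Phenol 6 has two fewer heteroatom substituents than 10, and its remaining two ring hydrogens are distinguished by their relation to OMe and OAc.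

**6 to 5.** One O–CH3 bond is re-formed. Compound 5 has a twofold axis, so its two methoxy groups are equivalent and the three oxygens of 10 are told apart without any protecting-group manoeuvre. The forward step must stop after one demethylation, which the phenoxide formed in the first cleavage should ensure.

**5 to 3 and 4.** Both aryl–aryl bonds are cut. A twofold Suzuki–Miyaura coupling of diiodide 3 with two equivalents of phenylboronic acid 4 installs both phenyl groups in one operation and again uses the symmetry.

**3 to 1.** The two C–I bonds are cut. Each methoxy group of veratrole 1 directs lithiation to its own ortho position, so dilithio compound 2 and then 3 should form with no regiochemical question from a bulk chemical.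

## Roads not taken

Alternative 1: The benzene ring of the resorcinol is cut between the carbons that become C3a and C7a, leading back to cyclobutenone A1 and from there to diisopropyl squarate A3. In the forward key step heating A1 opens the four-membered ring to a dienylketene, the ketene carbon bonds to the terminal vinyl carbon, and tautomerisation gives pentasubstituted phenol A2. Lewis-acid cleavage of the isopropyl ether of A2 would give 10. Merits: every substituent is placed by the order of two nucleophilic additions to A3, so there is no regiochemical question, and the two oxygens that must end as hydroxyl and methoxy are differentiated from the start. Weak points: A1 needs two cryogenic organolithium additions and O-methylation of a tertiary alkoxide on a strained, acid-sensitive ring, and A3 is far more costly than veratrole 1. Comparison: in regiochemical certainty this road is better than steps 3 to 6 of the chosen plan, and it reaches 10 in about the same number of operations. Against it the chosen plan sets bulk starting materials, robust cross-coupling and aromatic substitution steps, and no thermolysis of a sensitive intermediate. This road also ends at the arene and leaves the lactone annulation open, so it competes with steps 1 to 6 and not with the key step.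

Alternative 2: The O1–C7a bond is cut, leading to diarylacetic acid A4, which would come from phenol 6 by acid-catalysed alkylation para to the free hydroxyl. In the forward key step DDQ converts A4 to its para-quinone methide, the carboxyl group adds to the ring carbon that becomes C7a, and a second oxidation gives quinone methide acetate A5. Deacetylation of A5 would then give 16. Merits: the third ring oxygen is introduced by the lactonisation itself, so the acetylation, bromination and hydroxylation of the chosen plan are not needed, and the route is about two steps shorter. Weak points: the carboxylate must add to a ring carbon of the quinone methide, not to the more electrophilic exocyclic carbon, and an acid of this type can undergo oxidative decarboxylation in place of hydride loss. The acetate must then be removed from the finished base-sensitive chromophore. Comparison: on step count this road is better. Against it the chosen plan has the C7a oxygen in place before the lactone is formed, a last step that is a plain dehydrogenation with nothing to deprotect afterwards, and a key step in which the pendant aryl group is varied by changing a commercial aldehyde.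

Alternative 3: Three bonds of the arene are cut (those that become C5–C6, C7–C7a and C3a–C7a), leading to chromium carbene complex A6, (CO)5Cr=C(OMe)C(Ph)=CH2, and alkynylboronate A7. In the forward key step a Dötz benzannulation joins A6, A7 and one carbonyl ligand into boryl phenol A8, and oxidation of the C–B bond of A8 would give 10. Merits: the hexasubstituted ring is made in one step with the methoxy group and both phenyl groups already placed, and 10 would be reached in roughly half the number of steps. Weak points: the method uses stoichiometric chromium, and the alkyne carries two substituents of similar bulk, so the required orientation (boron next to the methoxy-bearing carbon) is not secured by sterics alone. Cyclopentannulation competes with internal aryl alkynes, and the doubly ortho-substituted aryl boronate A8 is prone to protodeboronation. Comparison: in brevity and convergence this road is clearly better. Against it the chosen plan avoids a stoichiometric toxic metal and fixes regiochemistry by symmetry and by well-established directing effects. Like Alternative 1, this road supplies only the arene and could be combined with the same key step.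

Key step: step 7

## Route

Step 1
Reactants: 1 veratrole (1,2-dimethoxybenzene)
Product: 3 1,4-diiodo-2,3-dimethoxybenzene, via 3,6-dilithioveratrole 2 (not isolated)
Conditions: n-BuLi (3 equiv), TMEDA (3 equiv), Et2O/hexane, 0 °C to reflux; then I2 (3 equiv), THF, −78 °C to rt
Reagents that add atoms: iodine, II
Why: Double directed ortho-metalation: each methoxy group directs n-BuLi/TMEDA to its free ortho position, and iodine traps the dilithio species at both carbons; the symmetry of 1 leaves no regiochemical question.

Step 2
Reactants: 3 1,4-diiodo-2,3-dimethoxybenzene; 4 phenylboronic acid
Product: 5 2,3-dimethoxy-1,4-diphenylbenzene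
Conditions: 4 (2.4 equiv), Pd(PPh3)4 (5 mol%), K2CO3 (4 equiv), toluene/EtOH/H2O, 90 °C
Reagents that add atoms: phenylboronic acid (second equivalent of 4), OB(O)c1ccccc1
Why: Twofold Suzuki–Miyaura coupling in which each C–I bond takes up one phenyl group from its own equivalent of 4; aryl iodides with one ortho methoxy group couple readily with phenylboronic acid, and both sites are equivalent.

Step 3
Reactants: 5 2,3-dimethoxy-1,4-diphenylbenzene
Product: 6 2-methoxy-3,6-diphenylphenol
Conditions: NaSEt (3 equiv), DMF, 120 °C; then 1 M HCl
Reagents that add atoms: none
Why: Nucleophilic (SN2) O-demethylation by thiolate; the two methoxy groups are equivalent, and the phenoxide formed by the first cleavage makes the second aryloxide a poor leaving group, so the reaction should stop at the monophenol.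

Step 4
Reactants: 6 2-methoxy-3,6-diphenylphenol
Product: 7 2-methoxy-3,6-diphenylphenyl acetate
Conditions: Ac2O, pyridine, DMAP (cat.), CH2Cl2, rt
Reagents that add atoms: acetic anhydride, CC(=O)OC(C)=O
Why: DMAP-catalysed O-acylation of a hindered phenol; the acetate turns the strongest ring activator into a weak one so that the methoxy group directs the next step.

Step 5
Reactants: 7 2-methoxy-3,6-diphenylphenyl acetate
Product: 8 3-bromo-6-methoxy-2,5-diphenylphenyl acetate
Conditions: NBS (1.05 equiv), MeCN, 0 °C to rt
Reagents that add atoms: N-bromosuccinimide, O=C1CCC(=O)N1Br
Why: Electrophilic aromatic bromination; in acetates of guaiacol type the methoxy group outranks the acetoxy group and directs para to itself, and the oxygenated central ring is more electron-rich than the two phenyl rings.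

Step 6
Reactants: 8 3-bromo-6-methoxy-2,5-diphenylphenyl acetate
Product: 10 4-methoxy-2,5-diphenylbenzene-1,3-diol, via 3-bromo-6-methoxy-2,5-diphenylphenol 9 (not isolated)
Conditions: Pd2(dba)3 (2 mol%), tBuXPhos (8 mol%), KOH (5 equiv), 1,4-dioxane/H2O, 100 °C, argon; then 1 M HCl
Reagents that add atoms: potassium hydroxide, [K+].[OH-]
Why: Palladium-catalysed hydroxylation of an aryl bromide with hydroxide (C–O cross-coupling with a bulky biarylphosphine); the same hydroxide saponifies the acetate first, so one operation should release both hydroxyl groups.

Step 7
Reactants: 10 4-methoxy-2,5-diphenylbenzene-1,3-diol; 11 4-hydroxybenzaldehyde; 12 carbon monoxide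
Product: 15 rac-6-hydroxy-3-(4-hydroxyphenyl)-5-methoxy-4,7-diphenylbenzofuran-2(3H)-one, via diaryl carbinol 13 (not isolated), via ortho-quinone methide 14 (not isolated)
Conditions: Pd(OAc)2 (5 mol%), Xantphos (6 mol%), (PhO)2P(O)OH (20 mol%), CO (1 atm), 1,4-dioxane, 80 °C, 10 added by syringe pump to 11 (3 equiv), air excluded
Reagents that add atoms: none
Why: Proposed new method: the phosphoric acid diester should activate aldehyde 11, the single free ring carbon of 10 (ortho to one hydroxyl and para to the other) should attack it in a Friedel–Crafts hydroxyalkylation to give carbinol 13, and loss of water should give ortho-quinone methide 14, which both hydroxyaryl rings stabilise. Zerovalent palladium, formed from Pd(OAc)2 and Xantphos under CO, should add to the exocyclic carbon of 14 to give an η3-benzyl complex of divalent palladium with the C7a oxygen as phenoxide; CO should then insert into the Pd–C bond, and C–O reductive elimination from the acyl phenoxide should release 15 and return zerovalent palladium. The closest known reaction type is the palladium-catalysed carbonylative [4+1] annulation of ortho-hydroxybenzyl alcohols to benzofuran-2(3H)-ones, taken to pass through the same kind of quinone methide; new here is that the quinone methide is made in the same flask from a phenol and an aldehyde. The five-membered lactone closes by formal [4+1] union of the O=C–C=C unit of 14 with CO, the last bond being O1–C2 formed from a six-membered palladacycle. C3 is formed racemic with no controlling element, which is of no consequence because step 8 makes it trigonal. Site selectivity is secured because 10 has one unsubstituted ring carbon and only the hydroxyl ortho to it can close a ring, the other being para. Chemoselectivity for capture of 14 by palladium over capture by a second molecule of 10 is helped by slow addition of 10 to excess 11 and by the phenyl group next to the nucleophilic carbon, which disfavours a second arylation at the same carbon.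

Step 8
Reactants: 15 rac-6-hydroxy-3-(4-hydroxyphenyl)-5-methoxy-4,7-diphenylbenzofuran-2(3H)-one
Product: 16 3-(4-hydroxyphenyl)-5-methoxy-4,7-diphenylbenzofuran-2,6-dione
Conditions: DDQ (1.05 equiv), 1,4-dioxane, rt
Reagents that add atoms: none
Why: Quinone dehydrogenation of a para-hydroxybenzylic C–H: DDQ should abstract hydride from C3, which is doubly benzylic and conjugated through C3a with the C6 hydroxyl, and loss of the phenolic proton gives the quinone methide; the C3 stereocentre disappears and no protecting group remains to be removed.

## Compound list

1 | veratrole (1,2-dimethoxybenzene) | COc1ccccc1OC | starting material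
2 | 3,6-dilithioveratrole (1,4-dilithio-2,3-dimethoxybenzene) | [Li]c1ccc([Li])c(OC)c1OC | intermediate
3 | 1,4-diiodo-2,3-dimethoxybenzene | COc1c(I)ccc(I)c1OC | intermediate
4 | phenylboronic acid | OB(O)c1ccccc1 | starting material
5 | 2,3-dimethoxy-1,4-diphenylbenzene | COc1c(-c2ccccc2)ccc(-c2ccccc2)c1OC | intermediate
6 | 2-methoxy-3,6-diphenylphenol | COc1c(O)c(-c2ccccc2)ccc1-c1ccccc1 | intermediate
7 | 2-methoxy-3,6-diphenylphenyl acetate | COc1c(OC(C)=O)c(-c2ccccc2)ccc1-c1ccccc1 | intermediate
8 | 3-bromo-6-methoxy-2,5-diphenylphenyl acetate | COc1c(OC(C)=O)c(-c2ccccc2)c(Br)cc1-c1ccccc1 | intermediate
9 | 3-bromo-6-methoxy-2,5-diphenylphenol | COc1c(O)c(-c2ccccc2)c(Br)cc1-c1ccccc1 | intermediate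
10 | 4-methoxy-2,5-diphenylbenzene-1,3-diol | COc1c(O)c(-c2ccccc2)c(O)cc1-c1ccccc1 | intermediate
11 | 4-hydroxybenzaldehyde | O=Cc1ccc(O)cc1 | starting material
12 | carbon monoxide | [C-]#[O+] | starting material
13 | 4-[hydroxy(4-hydroxyphenyl)methyl]-6-methoxy-2,5-diphenylbenzene-1,3-diol (racemic) | COc1c(O)c(-c2ccccc2)c(O)c(C(O)c2ccc(O)cc2)c1-c1ccccc1 | intermediate
14 | 3-hydroxy-6-[(4-hydroxyphenyl)methylidene]-4-methoxy-2,5-diphenylcyclohexa-2,4-dien-1-one (geometry of the exocyclic double bond not defined) | COC1=C(c2ccccc2)C(=Cc2ccc(O)cc2)C(=O)C(c2ccccc2)=C1O | intermediate
15 | 6-hydroxy-3-(4-hydroxyphenyl)-5-methoxy-4,7-diphenylbenzofuran-2(3H)-one (racemic at C3) | COc1c(O)c(-c2ccccc2)c2OC(=O)C(c3ccc(O)cc3)c2c1-c1ccccc1 | intermediate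
16 | 3-(4-hydroxyphenyl)-5-methoxy-4,7-diphenylbenzofuran-2,6-dione (no stereocentre) | COC1=C(c2ccccc2)C2=C(c3ccc(O)cc3)C(=O)OC2=C(c2ccccc2)C1=O | target

## Step count and risks

Total step count: 8. Longest linear sequence: 8 steps (1 to 16).

**Step 7 (key step, Proposed new method).** The most likely failure is that palladium and carbon monoxide intercept the quinone methide too slowly. A second arylation by the resorcinol, or reduction by a Pd–H species formed from CO and the released water, would then take over. The very stabilised benzylpalladium species may also ionise back before CO inserts. Fallback by known chemistry: setting out from 10, acid-catalysed Friedel–Crafts alkylation with commercial 4-hydroxymandelic acid (acetic acid with catalytic H2SO4, heating) should give 2-(2,4-dihydroxy-5-methoxy-3,6-diphenylphenyl)-2-(4-hydroxyphenyl)acetic acid F1. F1 should lactonise in the same flask onto the ortho hydroxyl and so come back to the route at 15. This is the established two-component synthesis of 3-arylbenzofuran-2(3H)-ones from phenols and mandelic acids; it forms C3–C3a and O1–C2 but brings the C2–C3 bond in ready-made.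

**Step 5.** Loss of regiocontrol is the main concern. The methoxy group is flanked on both sides and may be twisted out of conjugation, which would allow bromination para to the acetoxy group or on a phenyl ring. Fallback: setting out from symmetric 5, where both open positions of the central ring are equivalent, bromination with NBS should give 1-bromo-3,4-dimethoxy-2,5-diphenylbenzene F2. Palladium-catalysed hydroxylation as in step 6 should then give 3,4-dimethoxy-2,5-diphenylphenol F3. Thiolate demethylation of F3 is expected at the methoxy group meta to the phenoxide, because cleavage para to it would generate a hydroquinone dianion, and this comes back to the route at 10. The regiochemical decision is thereby moved from an electrophilic substitution to a nucleophilic dealkylation.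

**Step 6.** Saponification of the acetate leaves a hindered, electron-rich bromophenoxide. Oxidative addition may then be slow and give way to hydrodebromination, and the resorcinol dianion may be oxidised by traces of air in hot base. Fallback: setting out from 8, Miyaura borylation (B2pin2, Pd(dppf)Cl2, KOAc, 1,4-dioxane, 90 °C), which leaves the acetate intact, should give 6-methoxy-2,5-diphenyl-3-(4,4,5,5-tetramethyl-1,3,2-dioxaborolan-2-yl)phenyl acetate F4. Oxidation of the C–B bond with H2O2 and NaOH at 0 °C, which also cleaves the acetate, comes back to the route at 10 under much milder basic conditions.

**Step 3.** Incomplete conversion, or a second demethylation at the temperature needed for the first cleavage, may occur. Fallback: setting out from 5, exhaustive demethylation with BBr3 (CH2Cl2, −78 °C to rt) should give 3,6-diphenylbenzene-1,2-diol F5. Mono-O-methylation of this symmetric catechol with one equivalent of MeI and Li2CO3 in DMF comes back to the route at 6.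

## Further compounds

F1 | step 7 | 2-(2,4-dihydroxy-5-methoxy-3,6-diphenylphenyl)-2-(4-hydroxyphenyl)acetic acid (racemic) | COc1c(O)c(-c2ccccc2)c(O)c(C(C(=O)O)c2ccc(O)cc2)c1-c1ccccc1
F2 | step 5 | 1-bromo-3,4-dimethoxy-2,5-diphenylbenzene | COc1c(-c2ccccc2)cc(Br)c(-c2ccccc2)c1OC
F3 | step 5 | 3,4-dimethoxy-2,5-diphenylphenol | COc1c(-c2ccccc2)cc(O)c(-c2ccccc2)c1OC
F4 | step 6 | 6-methoxy-2,5-diphenyl-3-(4,4,5,5-tetramethyl-1,3,2-dioxaborolan-2-yl)phenyl acetate | COc1c(OC(C)=O)c(-c2ccccc2)c(B2OC(C)(C)C(C)(C)O2)cc1-c1ccccc1
F5 | step 3 | 3,6-diphenylbenzene-1,2-diol | Oc1c(-c2ccccc2)ccc(-c2ccccc2)c1O
A1 | alternative 1 | 3-isopropoxy-4-methoxy-2-phenyl-4-(1-phenylvinyl)cyclobut-2-en-1-one (racemic) | COC1(C(=C)c2ccccc2)C(=O)C(c2ccccc2)=C1OC(C)C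
A2 | alternative 1 | 3-isopropoxy-4-methoxy-2,5-diphenylphenol | COc1c(OC(C)C)c(-c2ccccc2)c(O)cc1-c1ccccc1
A3 | alternative 1 | diisopropyl squarate (3,4-diisopropoxycyclobut-3-ene-1,2-dione) | CC(C)OC1=C(OC(C)C)C(=O)C1=O
A4 | alternative 2 | 2-(4-acetoxyphenyl)-2-(4-hydroxy-3-methoxy-2,5-diphenylphenyl)acetic acid (racemic) | COc1c(O)c(-c2ccccc2)cc(C(C(=O)O)c2ccc(OC(C)=O)cc2)c1-c1ccccc1
A5 | alternative 2 | 4-(5-methoxy-2,6-dioxo-4,7-diphenyl-2,6-dihydrobenzofuran-3-yl)phenyl acetate | COC1=C(c2ccccc2)C2=C(c3ccc(OC(C)=O)cc3)C(=O)OC2=C(c2ccccc2)C1=O
A6 | alternative 3 | pentacarbonyl[methoxy(1-phenylvinyl)carbene]chromium, (CO)5Cr=C(OMe)C(Ph)=CH2 | COC(C(=C)c1ccccc1)=[Cr](=C=O)(=C=O)(=C=O)(=C=O)=C=O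
A7 | alternative 3 | 2-(phenylethynyl)-4,4,5,5-tetramethyl-1,3,2-dioxaborolane | CC1(C)OB(C#Cc2ccccc2)OC1(C)C
A8 | alternative 3 | 4-methoxy-2,5-diphenyl-3-(4,4,5,5-tetramethyl-1,3,2-dioxaborolan-2-yl)phenol | COc1c(B2OC(C)(C)C(C)(C)O2)c(-c2ccccc2)c(O)cc1-c1ccccc1
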